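Atom labels used throughout: ring O1, C2 (aryl), C3, C4, C5; C9 is the CH2O carbon on C3; C7' is the benzylic carbon on C4. The same labels are kept for these atoms in every intermediate.

## Analysis of the target

The target is a 2,3,4-trisubstituted oxolane: C2 carries a 4-hydroxy-3-methoxyphenyl group, C3 the C9H2 ester, C4 the C7'H2-guaiacyl group, and C5 is CH2. It is the C9 (2R)-2-methylbutanoate of (2R,3S,4S)-lariciresinol. The three ring stereocentres are contiguous, with the aryl group at C2 trans to C9 and C9 cis to C7'. The fourth stereocentre sits in the acyl chain, is independent of the ring and is best bought. C2–O1 is a benzylic ether para to an oxygenated arene: acid ionises it (epimerisation at C2, Friedel–Crafts closure onto the second arene) and Pd/H2 can cut it. The ester tolerates neither hydroxide nor hydride, its α-centre can epimerise when the acid is activated, and two free phenols compete with the C9 hydroxyl for electrophiles. The hard points are the cis relation of the C3 and C4 branches, which cannot be reached by equilibration, and telling the two branches C9 and C7' apart. The strategy rests on two facts: C2–O1–C5 is a C–O–C unit bonded to C3 and C4, and C9 and C7' are cis. The ring is therefore the adduct of a carbonyl ylide ArCH=O(+)–CH2(−) with a C3=C4 alkene whose two branches are tied into a lactone, so the cis relation becomes a ring fusion.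

## Retrosynthetic reasoning

**16 ⇒ 14 + 15.** The C9–O acyl bond is cut last. The ester is the most fragile group towards base and hydride, and the stereocentre of 15 is safest if the acid arrives unchanged at the end. The forward reaction must acylate the one aliphatic hydroxyl of 14 in the presence of two phenols without activating 15 as an acyl electrophile; a Mitsunobu esterification does both.

**14 ⇒ 13 ⇒ 12.** C9 is raised to a carboxylic acid (13) and its oxygen is reconnected to C7' as a γ-lactone (12), with both phenols as benzyl ethers. The lactone supplies C7' at the alcohol level with a good benzylic leaving group, and C9 at the acid level. One hydrogenolysis then turns C7' into CH2, frees the carboxyl group and removes both benzyl groups, and a hydride reduction of the acid gives 14. The forward hydrogenolysis has to cut the benzylic acyloxy bond and spare the benzylic ether C2–O1.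

**12 ⇒ 8 + 10 (from 9).** The C7'–aryl bond is cut. C7' is then at the aldehyde level, masked with the C9 carboxyl group as the cis-fused lactol 8. The aryl Grignard reagent 10 opens the lactol, adds to the aldehyde, and the hydroxy acid 11 closes to 12. The configuration at C7' does not matter because that centre is reduced to CH2.

**8 ⇒ 7.** The lactol hydroxyl is exchanged for the chiral alkoxy group of 7. This auxiliary has two tasks: it keeps C7' at the aldehyde level, and its acetal stereocentre next to C4 decides which face of the alkene reacts. The centre is discarded once the ring stereocentres exist.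

**7 ⇒ 5 + 6.** This is the key disconnection: C2–C3 and C4–C5 are cut together, which removes the oxolane ring and all three ring stereocentres in one retro-(3+2) step. It leaves the carbonyl ylide 6 and the butenolide 5. The cut is made here because it is the only one that uses the C–O–C unit as a single three-atom building block and turns the cis relation of C9 and C7' into the ring fusion of a bicyclic lactone. The forward reaction must add anti to the alkoxy group of 5, place the aryl group exo, and join the CH2 terminus of 6 to the β-carbon C4.

**6 ⇒ 4 ⇒ 3 ⇒ 1 + 2.** The ylide 6 is the 1,3-elimination product of the α-chloro silylmethyl ether 4, which comes from the symmetrical acetal 3 of aldehyde 1 with alcohol 2. The phenol of 1 is a benzyl ether and not a silyl ether. Fluoride would strip a phenolic silyl group, and the para-phenoxide would expel chloride from the benzylic carbon as a quinone methide before any ylide could form. The benzyl groups then leave in the hydrogenolysis that opens the lactone, so they cost no step.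

## Alternatives that were turned down

**Alternative 1:** The cuts are C2–C3 and O1–C5, with C5 carried as a lactone carbonyl. In the forward key step a chiral phosphoric acid catalyses the allylboration of 4-(tert-butyldimethylsilyloxy)-3-methoxybenzaldehyde A1 by the ester-bearing (Z)-allylboronate A2. A chair transition state sets C2 and C3 anti, and the borate alkoxide closes onto the ester to give the trans α-methylene lactone A3.
- For: the asymmetric induction is catalytic and needs no auxiliary. On this point it is stronger than the chosen route. Two stereocentres and a ring form in one step, and the exocyclic methylene is ready to take the second arene by conjugate addition.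
- Against: the ring that forms has C5 at the wrong oxidation level. The carbonyl must later be reduced to CH2 with a silane and a Lewis acid while the ionisable C2–O1 bond is present. C4 is set only afterwards, by protonation of a lactone enolate, and the required cis arrangement is the less stable one at an epimerisable centre. Ester-substituted allylboronates are sluggish, and enantiocontrol with an electron-rich aldehyde is not assured. Aryl and alkyl silyl ethers must later be told apart.
- Comparison: the chosen strategy sets all three ring stereocentres in one step and fixes the C3/C4 relation by ring fusion, not by a kinetic protonation.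

**Alternative 2:** The cuts are C4–C7' and C2–C3; no ring is opened. In the forward key step the lithiated dithiane A4 adds to the β-carbon of the enantiomeric butenolide A5 anti to the alkoxy group. The lactone enolate then adds to aldehyde A1 anti to the new substituent, giving the trans,trans lactone A6.
- For: both bonds and the C3 and C4 centres form in one flask. The regiochemistry is beyond doubt, since the nucleophile goes to the β-carbon and the electrophile to the α-carbon. On predictability it is stronger than the cycloaddition.
- Against: the oxolane ring is not made. The acetal carbon becomes C5, so after desulfurisation both the lactone and the acetal carbon must be reduced, and the ring must then be closed through the C2 benzylic cation under acid with both electron-rich arenes present. Those are the conditions under which such ethers epimerise and cyclise onto the neighbouring arene. C2 is set only thermodynamically, and stoichiometric sulfur and Raney Ni are needed.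
- Comparison: the chosen strategy closes the ring and sets C2 together with C3 and C4, and it passes its acid step before the second arene is in the molecule.

**Alternative 3:** The cut is C3–C4. In the forward key step Cp2TiCl (trivalent titanium) opens the terminal epoxide of the cinnamyl ether A7 to a C3 radical. This adds 5-exo to the styrene, and the benzylic radical at C7' is reduced to CH2, giving bis-silylated (2R,3S,4S)-lariciresinol A8.
- For: ring, C3, C4, the free C9 hydroxyl and the C7' methylene all appear in one step. Only esterification and desilylation follow, with no chemoselectivity problem. In end-game economy it is clearly stronger than the chosen route.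
- Against: the C2 stereocentre must be made beforehand by an asymmetric route to the epoxy carbinol and carried through an etherification, so the precursor is several steps long. The two new centres come from a chair-like radical transition state with one resident substituent, so the 3,4-cis relation is a preference and not a constraint. More than two equivalents of the titanium reagent are consumed.
- Comparison: the chosen strategy takes its absolute configuration from a crystalline auxiliary, has a three-step precursor, and enforces cis by geometry. It pays with a longer sequence after the key step.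

Key step: step 3

Remark: 5 and 9 are treated as catalogue compounds; otherwise 5 is one acetalisation and crystallisation from 5-hydroxyfuran-2(5H)-one and (1R,2S,5R)-menthol, and 9 is one benzylation of 4-bromo-2-methoxyphenol.

## Route

Step 1
Reactants: 1 4-(benzyloxy)-3-methoxybenzaldehyde; 2 (trimethylsilyl)methanol
Product: 3 4-(benzyloxy)-3-methoxybenzaldehyde bis[(trimethylsilyl)methyl] acetal
Conditions: 2 (3 equiv), TsOH·H2O (2 mol%), benzene, reflux over 4 Å MS (Soxhlet); Et3N quench
Reagents that add atoms: none
Why: Acid-catalysed acetalisation driven by removal of water on the sieves; the symmetrical acetal is chosen so that ionisation in step 2 can give only one chloro ether. The phenol is a benzyl ether because a silyl ether would be cleaved by the fluoride of step 3.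

Step 2
Reactants: 3 4-(benzyloxy)-3-methoxybenzaldehyde bis[(trimethylsilyl)methyl] acetal
Product: 4 chloro[4-(benzyloxy)-3-methoxyphenyl]methyl (trimethylsilyl)methyl ether (racemic)
Conditions: AcCl (1.1 equiv), ZnBr2 (0.5 mol%), CH2Cl2, 0 °C to rt; evaporate at 0.1 mbar, use crude under argon
Reagents that add atoms: acetyl chloride, CC(=O)Cl
Why: Acetal-to-α-chloro ether exchange with an acyl chloride under ZnBr2 catalysis: one alkoxy group is acylated and leaves as its acetate, and chloride captures the p-alkoxybenzyl oxocarbenium ion. The new stereocentre is racemic and becomes planar in the ylide.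

Step 3
Reactants: 4 chloro[4-(benzyloxy)-3-methoxyphenyl]methyl (trimethylsilyl)methyl ether; 5 (5R)-5-[(1R,2S,5R)-menthyloxy]furan-2(5H)-one
Product: 7 (1R,4R,5S,8R)-8-[4-(benzyloxy)-3-methoxyphenyl]-4-[(1R,2S,5R)-menthyloxy]-3,7-dioxabicyclo[3.3.0]octan-2-one (cis-fused, aryl exo, new ring anti to the menthyloxy group), via carbonyl ylide 6 (not isolated)
Conditions: 4 (2.5 equiv, slow addition), CsF (4 equiv, dried), MeCN, rt
Reagents that add atoms: none
Why: Fluoride attacks silicon of 4 and chloride leaves in a 1,3-elimination, giving the non-stabilised carbonyl ylide 6, an allyl-anion-type 4π dipole over C2–O1–C5, which adds in a concerted suprafacial (3+2) cycloaddition to the electron-poor C3=C4 bond of 5. The closest known reaction types are the (3+2) additions of carbonyl ylides made by this silicon-based 1,3-elimination to α,β-unsaturated esters, and the anti-selective dipolar cycloadditions of 5-alkoxybutenolides. The oxolane ring is closed by the intermolecular cycloaddition itself, C2–C3 and C4–C5 forming in the same step, so no separate cyclisation is involved. C3 and C4 are set cis because addition to the ring alkene is suprafacial, and their absolute sense follows from approach of 6 to the face of 5 opposite the menthyloxy group on the (R)-acetal carbon C7'. C2 is set by exo approach with the aryl group in the outside position of the ylide, away from the lactone ring, which puts it trans to C9; this is also the more stable epimer and can be corrected by acid in step 4. The step also needs regiocontrol: aryl conjugation and the p-alkoxy donor place the larger HOMO coefficient on the CH2 terminus, which should bond to the β-carbon C4 where the LUMO coefficient is largest, and this pairing also keeps the bulky ArCH terminus away from the menthyloxy-bearing carbon. 4 is used in excess and added slowly because 6 can also collapse to the epoxide.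

Step 4
Reactants: 7 the menthyloxy lactone acetal from step 3
Product: 8 (1R,5S,8R)-8-[4-(benzyloxy)-3-methoxyphenyl]-4-hydroxy-3,7-dioxabicyclo[3.3.0]octan-2-one (lactol, both anomers)
Conditions: 2 M HCl, 1,4-dioxane, 60 °C
Reagents that add atoms: water, O
Why: Acid hydrolysis of the acyloxy acetal; the freed aldehyde acid rests as the cis-fused lactol, which keeps C4 from enolising. Any C2 epimer from endo addition should equilibrate to the aryl-exo isomer under the same acid by reversible ionisation of C2–O1, and no second arene is present yet to trap that cation.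

Step 5
Reactants: 8 the lactol from step 4; 9 1-(benzyloxy)-4-bromo-2-methoxybenzene
Product: 12 (1R,5S,8R)-4,8-bis[4-(benzyloxy)-3-methoxyphenyl]-3,7-dioxabicyclo[3.3.0]octan-2-one (both epimers at C4 of the bicycle, which is C7'), via aryl Grignard reagent 10 (not isolated), via hydroxy acid 11 (not isolated)
Conditions: 9 (3.3 equiv), Mg, THF, rt; then 8, THF, −78 to 0 °C; then 1 M HCl, rt
Reagents that add atoms: none
Why: Grignard addition to a pseudo-acid: the first equivalent of 10 deprotonates the lactol and opens it to the formyl carboxylate, the second adds to the aldehyde, and acidification closes the γ-lactone of 11. The new carbinol centre at C7' is uncontrolled and is removed in step 6; the low temperature and the low standing concentration of free aldehyde guard C4 against enolisation.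

Step 6
Reactants: 12 the diaryl lactone from step 5
Product: 13 (2R,3R,4S)-2-(4-hydroxy-3-methoxyphenyl)-4-[(4-hydroxy-3-methoxyphenyl)methyl]oxolane-3-carboxylic acid
Conditions: H2 (1 atm), 10% Pd/C, EtOAc–EtOH, rt; stop after uptake of 3 equiv H2
Reagents that add atoms: none
Why: Pd-catalysed hydrogenolysis: the benzylic acyloxy bond C7'–O and the two aryl benzyl ethers should be cut faster than the dialkyl-type benzylic ether C2–O1. C7' becomes CH2, the carboxyl group on C3 is released, and C2, C3 and C4 are untouched.

Step 7
Reactants: 13 the diphenol acid from step 6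
Product: 14 (2R,3S,4S)-lariciresinol, 4-[(2R,3S,4S)-4-[(4-hydroxy-3-methoxyphenyl)methyl]-3-(hydroxymethyl)oxolan-2-yl]-2-methoxyphenol
Conditions: BH3·THF (5 equiv), THF, 0 °C to rt; then MeOH, H2O
Reagents that add atoms: none
Why: Borane reduces a carboxylic acid through its acyloxyborane in preference to everything else present; the phenols only form borate esters that methanol cleaves. The neutral work-up leaves C2–O1 and the ring stereocentres alone.

Step 8
Reactants: 14 (2R,3S,4S)-lariciresinol; 15 (2R)-2-methylbutanoic acid
Product: 16 [(2R,3S,4S)-2-(4-hydroxy-3-methoxyphenyl)-4-[(4-hydroxy-3-methoxyphenyl)methyl]oxolan-3-yl]methyl (2R)-2-methylbutanoate (target)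
Conditions: 15 (1.5 equiv), PPh3, DIAD (1.3 equiv each), THF, 0 °C to rt
Reagents that add atoms: none
Why: Mitsunobu esterification: the C9 hydroxyl is activated as its alkoxyphosphonium ion and displaced by the carboxylate of 15 at a CH2 carbon. The carboxylic acid is by about five pKa units the stronger pronucleophile, so the phenols should stay free, and because 15 is never made into an acyl electrophile its α-stereocentre cannot racemise.

## Compound list

1 | 4-(benzyloxy)-3-methoxybenzaldehyde | O=Cc1ccc(OCc2ccccc2)c(OC)c1 | starting material
2 | (trimethylsilyl)methanol | C[Si](C)(C)CO | starting material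
3 | 4-(benzyloxy)-3-methoxybenzaldehyde bis[(trimethylsilyl)methyl] acetal | C[Si](C)(C)COC(OC[Si](C)(C)C)c1ccc(OCc2ccccc2)c(OC)c1 | intermediate
4 | chloro[4-(benzyloxy)-3-methoxyphenyl]methyl (trimethylsilyl)methyl ether (racemic) | C[Si](C)(C)COC(Cl)c1ccc(OCc2ccccc2)c(OC)c1 | intermediate
5 | (5R)-5-[(1R,2S,5R)-menthyloxy]furan-2(5H)-one | O=C1C=C[C@H](O[C@@H]2C[C@H](C)CC[C@H]2C(C)C)O1 | starting material
6 | carbonyl ylide [4-(benzyloxy)-3-methoxyphenyl]CH=O(+)–CH2(−) | [CH2-][O+]=Cc1ccc(OCc2ccccc2)c(OC)c1 | intermediate (not isolated)
7 | (1R,4R,5S,8R)-8-[4-(benzyloxy)-3-methoxyphenyl]-4-[(1R,2S,5R)-menthyloxy]-3,7-dioxabicyclo[3.3.0]octan-2-one | O=C1O[C@@H](O[C@@H]3C[C@H](C)CC[C@H]3C(C)C)[C@@H]2CO[C@@H](c4ccc(OCc5ccccc5)c(OC)c4)[C@H]12 | intermediate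
8 | (1R,5S,8R)-8-[4-(benzyloxy)-3-methoxyphenyl]-4-hydroxy-3,7-dioxabicyclo[3.3.0]octan-2-one (anomers) | O=C1OC(O)[C@@H]2CO[C@@H](c3ccc(OCc4ccccc4)c(OC)c3)[C@H]12 | intermediate
9 | 1-(benzyloxy)-4-bromo-2-methoxybenzene | COc1cc(Br)ccc1OCc1ccccc1 | starting material
10 | [4-(benzyloxy)-3-methoxyphenyl]magnesium bromide | COc1cc([Mg]Br)ccc1OCc1ccccc1 | intermediate (not isolated)
11 | (2R,3R,4S)-2-[4-(benzyloxy)-3-methoxyphenyl]-4-{[4-(benzyloxy)-3-methoxyphenyl](hydroxy)methyl}oxolane-3-carboxylic acid (carbinol epimers; bromomagnesium salt in the flask) | OC(=O)[C@@H]1[C@H](C(O)c2ccc(OCc3ccccc3)c(OC)c2)CO[C@H]1c1ccc(OCc2ccccc2)c(OC)c1 | intermediate (not isolated)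
12 | (1R,5S,8R)-4,8-bis[4-(benzyloxy)-3-methoxyphenyl]-3,7-dioxabicyclo[3.3.0]octan-2-one (C4 epimers) | O=C1OC(c2ccc(OCc3ccccc3)c(OC)c2)[C@@H]2CO[C@@H](c3ccc(OCc4ccccc4)c(OC)c3)[C@H]12 | intermediate
13 | (2R,3R,4S)-2-(4-hydroxy-3-methoxyphenyl)-4-[(4-hydroxy-3-methoxyphenyl)methyl]oxolane-3-carboxylic acid | OC(=O)[C@@H]1[C@H](Cc2ccc(O)c(OC)c2)CO[C@H]1c1ccc(O)c(OC)c1 | intermediate
14 | (2R,3S,4S)-lariciresinol | OC[C@@H]1[C@H](Cc2ccc(O)c(OC)c2)CO[C@H]1c1ccc(O)c(OC)c1 | intermediate
15 | (2R)-2-methylbutanoic acid | CC[C@@H](C)C(=O)O | starting material
16 | [(2R,3S,4S)-2-(4-hydroxy-3-methoxyphenyl)-4-[(4-hydroxy-3-methoxyphenyl)methyl]oxolan-3-yl]methyl (2R)-2-methylbutanoate | CC[C@@H](C)C(=O)OC[C@@H]1[C@H](Cc2ccc(O)c(OC)c2)CO[C@H]1c1ccc(O)c(OC)c1 | target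

## Step count and least certain steps

Total step count: 8. Longest linear sequence: 8 steps (1 to 16); 5, 9 and 15 enter as bought partners.

**Step 3 (key step).** The most likely failure is loss of regiocontrol, with the ArCH terminus of 6 bonding to the β-carbon. Collapse of 6 to its epoxide and partial endo addition come next. The fallback makes the other regioisomer the productive one, because either end of the lactone tether can serve as the carbonyl.
- It sets out from 4, which is combined under the same conditions with the enantiomeric auxiliary (5S)-5-[(1S,2R,5S)-menthyloxy]furan-2(5H)-one F1.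
- The adduct with ArCH on the β-carbon is (1S,4S,5R,6R)-6-[4-(benzyloxy)-3-methoxyphenyl]-4-[(1S,2R,5S)-menthyloxy]-3,7-dioxabicyclo[3.3.0]octan-2-one F2. It has the acetal carbon as C9, the lactone carbonyl as C7', and the same (2R,3R,4S) ring.
- Acid hydrolysis would give the lactol (1S,5R,6R)-6-[4-(benzyloxy)-3-methoxyphenyl]-4-hydroxy-3,7-dioxabicyclo[3.3.0]octan-2-one F3.
- NaBH4 reduction of its aldehyde form and acidification would give the lactone (1S,5S,6R)-6-[4-(benzyloxy)-3-methoxyphenyl]-3,7-dioxabicyclo[3.3.0]octan-2-one F4.
- One equivalent of 10 at −78 °C would give the hydroxy ketone {(2R,3S,4S)-2-[4-(benzyloxy)-3-methoxyphenyl]-3-(hydroxymethyl)oxolan-4-yl}[4-(benzyloxy)-3-methoxyphenyl]methanone F5.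
- Hydrogenation over Pd/C in EtOH–AcOH would take the aryl ketone to CH2 and remove both benzyl groups. The fallback returns to the route at 14.

**Step 2.** The p-alkoxybenzyl chloride of 4 ionises easily, so it may hydrolyse or lose its silyl group to chloride while the acetate by-product is pumped off, and residual ester would consume fluoride. The fallback assembles the chloro ether directly instead of cleaving an acetal. It sets out from 1 and 2, which are treated with Me3SiCl in CH2Cl2 (hemiacetal, O-silyl hemiacetal, chloride). The only by-product is inert hexamethyldisiloxane, so the solution can be transferred to step 3 without concentration. It returns at 4, and no new compound is formed on the way (F0).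

**Step 5.** The ring-opened aldehyde may be enolised by the basic Grignard reagent. This epimerises C4 to the trans acid, which cannot lactonise. The fallback replaces the basic organometallic by a catalytic aryl transfer. It sets out from 8, to which [4-(benzyloxy)-3-methoxyphenyl]boronic acid is added with [Rh(cod)(OH)]2 and P(t-Bu)3 in dioxane–H2O at 60 °C. Acidic work-up lactonises the product, and the fallback returns at 12 with no new compound (F0).

**Step 6.** Over-reduction is the risk: once the para oxygen of the C2 arene is unmasked, C2–O1 can be hydrogenolysed as well, opening the oxolane. The fallback cuts the lactone bond by a quinone methide reduction that only the C7' arene can undergo.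
- It sets out from 8, which is treated with the Grignard reagent of (4-bromo-2-methoxyphenoxy)(tert-butyl)dimethylsilane F6.
- This gives the lactone (1R,5S,8R)-8-[4-(benzyloxy)-3-methoxyphenyl]-4-[4-(tert-butyldimethylsilyloxy)-3-methoxyphenyl]-3,7-dioxabicyclo[3.3.0]octan-2-one F7.
- Bu4NF with NaBH4 in THF unmasks the phenoxide, which expels the carboxylate as a quinone methide; hydride adds 1,6. The product is (2R,3R,4S)-2-[4-(benzyloxy)-3-methoxyphenyl]-4-[(4-hydroxy-3-methoxyphenyl)methyl]oxolane-3-carboxylic acid F8. The C2 arene is still a benzyl ether and cannot form a quinone methide.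
- A brief hydrogenolysis of the single aryl benzyl ether then returns to the route at 13.

**Step 8.** The alkoxyphosphonium ion may alkylate a phenol, within or between molecules, and displacement at the β-branched C9 may be slow. The fallback swaps selective esterification for exhaustive acylation followed by selective deacylation.
- It sets out from 14, which is acylated three times with 15 (EDC·HCl, catalytic DMAP, CH2Cl2, 0 °C).
- The product is the tris-ester [(2R,3S,4S)-2-{3-methoxy-4-[(2R)-2-methylbutanoyloxy]phenyl}-4-({3-methoxy-4-[(2R)-2-methylbutanoyloxy]phenyl}methyl)oxolan-3-yl]methyl (2R)-2-methylbutanoate F9.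
- Pyrrolidine at 0 °C cleaves only the two aryl esters, returning at 16.

## Further compounds

F1 | step 3 | (5S)-5-[(1S,2R,5S)-menthyloxy]furan-2(5H)-one | O=C1C=C[C@@H](O[C@H]2C[C@@H](C)CC[C@@H]2C(C)C)O1
F2 | step 3 | (1S,4S,5R,6R)-6-[4-(benzyloxy)-3-methoxyphenyl]-4-[(1S,2R,5S)-menthyloxy]-3,7-dioxabicyclo[3.3.0]octan-2-one | O=C1O[C@H](O[C@H]3C[C@@H](C)CC[C@@H]3C(C)C)[C@H]2[C@H](c4ccc(OCc5ccccc5)c(OC)c4)OC[C@@H]12
F3 | step 3 | (1S,5R,6R)-6-[4-(benzyloxy)-3-methoxyphenyl]-4-hydroxy-3,7-dioxabicyclo[3.3.0]octan-2-one (anomers) | O=C1OC(O)[C@H]2[C@H](c3ccc(OCc4ccccc4)c(OC)c3)OC[C@@H]12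
F4 | step 3 | (1S,5S,6R)-6-[4-(benzyloxy)-3-methoxyphenyl]-3,7-dioxabicyclo[3.3.0]octan-2-one | O=C1OC[C@H]2[C@H](c3ccc(OCc4ccccc4)c(OC)c3)OC[C@@H]12
F5 | step 3 | {(2R,3S,4S)-2-[4-(benzyloxy)-3-methoxyphenyl]-3-(hydroxymethyl)oxolan-4-yl}[4-(benzyloxy)-3-methoxyphenyl]methanone | OC[C@@H]1[C@H](C(=O)c2ccc(OCc3ccccc3)c(OC)c2)CO[C@H]1c1ccc(OCc2ccccc2)c(OC)c1
F0 | step 2 | none | none
F0 | step 5 | none | none
F6 | step 6 | (4-bromo-2-methoxyphenoxy)(tert-butyl)dimethylsilane | COc1cc(Br)ccc1O[Si](C)(C)C(C)(C)C
F7 | step 6 | (1R,5S,8R)-8-[4-(benzyloxy)-3-methoxyphenyl]-4-[4-(tert-butyldimethylsilyloxy)-3-methoxyphenyl]-3,7-dioxabicyclo[3.3.0]octan-2-one (C4 epimers) | O=C1OC(c2ccc(O[Si](C)(C)C(C)(C)C)c(OC)c2)[C@@H]2CO[C@@H](c3ccc(OCc4ccccc4)c(OC)c3)[C@H]12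
F8 | step 6 | (2R,3R,4S)-2-[4-(benzyloxy)-3-methoxyphenyl]-4-[(4-hydroxy-3-methoxyphenyl)methyl]oxolane-3-carboxylic acid | OC(=O)[C@@H]1[C@H](Cc2ccc(O)c(OC)c2)CO[C@H]1c1ccc(OCc2ccccc2)c(OC)c1
F9 | step 8 | [(2R,3S,4S)-2-{3-methoxy-4-[(2R)-2-methylbutanoyloxy]phenyl}-4-({3-methoxy-4-[(2R)-2-methylbutanoyloxy]phenyl}methyl)oxolan-3-yl]methyl (2R)-2-methylbutanoate | CC[C@@H](C)C(=O)OC[C@@H]1[C@H](Cc2ccc(OC(=O)[C@H](C)CC)c(OC)c2)CO[C@H]1c1ccc(OC(=O)[C@H](C)CC)c(OC)c1
A1 | alternative 1 | 4-(tert-butyldimethylsilyloxy)-3-methoxybenzaldehyde | COc1cc(C=O)ccc1O[Si](C)(C)C(C)(C)C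
A2 | alternative 1 | methyl (2Z)-4-(tert-butyldimethylsilyloxy)-2-[(4,4,5,5-tetramethyl-1,3,2-dioxaborolan-2-yl)methyl]but-2-enoate | COC(=O)/C(CB1OC(C)(C)C(C)(C)O1)=C\CO[Si](C)(C)C(C)(C)C
A3 | alternative 1 | (4S,5R)-5-[4-(tert-butyldimethylsilyloxy)-3-methoxyphenyl]-4-[(tert-butyldimethylsilyloxy)methyl]-3-methylideneoxolan-2-one | O=C1O[C@@H](c2ccc(O[Si](C)(C)C(C)(C)C)c(OC)c2)[C@H](CO[Si](C)(C)C(C)(C)C)C1=C
A4 | alternative 2 | 2-[4-(tert-butyldimethylsilyloxy)-3-methoxyphenyl]-1,3-dithiane | COc1cc(C2SCCCS2)ccc1O[Si](C)(C)C(C)(C)C
A5 | alternative 2 | (5S)-5-[(1S,2R,5S)-menthyloxy]furan-2(5H)-one | O=C1C=C[C@@H](O[C@H]2C[C@@H](C)CC[C@@H]2C(C)C)O1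
A6 | alternative 2 | 3,4-trans,4,5-trans 3-[aryl(hydroxy)methyl]-4-(2-aryl-1,3-dithian-2-yl)-5-[(1S,2R,5S)-menthyloxy]oxolan-2-one, aryl = 4-(tert-butyldimethylsilyloxy)-3-methoxyphenyl (carbinol epimer drawn arbitrarily) | O=C1[C@@H]([C@@H](O)c2ccc(O[Si](C)(C)C(C)(C)C)c(OC)c2)[C@H](C3(c4ccc(O[Si](C)(C)C(C)(C)C)c(OC)c4)SCCCS3)[C@@H](O[C@H]5C[C@@H](C)CC[C@@H]5C(C)C)O1
A7 | alternative 3 | 2-{(S)-[4-(tert-butyldimethylsilyloxy)-3-methoxyphenyl][(2E)-3-[4-(tert-butyldimethylsilyloxy)-3-methoxyphenyl]prop-2-en-1-yloxy]methyl}oxirane (either epoxide epimer) | COc1cc(/C=C/CO[C@@H](c2ccc(O[Si](C)(C)C(C)(C)C)c(OC)c2)C2CO2)ccc1O[Si](C)(C)C(C)(C)C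
A8 | alternative 3 | bis(tert-butyldimethylsilyl) ether of (2R,3S,4S)-lariciresinol | OC[C@@H]1[C@H](Cc2ccc(O[Si](C)(C)C(C)(C)C)c(OC)c2)CO[C@H]1c1ccc(O[Si](C)(C)C(C)(C)C)c(OC)c1
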